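**Retrosynthetic overview**

1. C1–O ether: Mitsunobu coupling of umbelliferone with a (2E)-allylic alcohol near the end. The coumarin bicycle is bought, so no ring is formed in the route.
2. C1–C2–C3(CH3): zirconium-catalysed methylalumination and hydroxymethylation of a terminal C2≡C3 alkyne, itself made from a C3 aldehyde by Ohira–Bestmann homologation.
3. C5 carbinol: ketoreductase reduction of a C3–C5 β-keto ester, obtained by Masamune–Brooks two-carbon extension of the C5 acid.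
4. C8 carbinol and prenyl end: chiral phosphoric acid-catalysed allylboration of ethyl (2E)-3-methyl-4-oxobut-2-enoate (which already carries the 6E alkene), then cross-metathesis with 2-methyl-2-butene.
5. Protecting groups: C8–OTBS throughout; C5–OTES is exchanged for the acetate before the final desilylation.

Assumption: the SMILES is read as the (2E,5S,6E,8R) isomer; locants C1–C12 of the side chain (C1 = OCH2, C12 = prenyl end) are used in the Why lines.

**Route**

Step 1
Reactants: 1 ethyl (2E)-3-methyl-4-oxobut-2-enoate; 2 2-allyl-4,4,5,5-tetramethyl-1,3,2-dioxaborolane (allylboronic acid pinacol ester)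
Product: 3 ethyl (2E,4R)-4-hydroxy-3-methylhepta-2,6-dienoate
Conditions: (R)-TRIP [(R)-3,3′-bis(2,4,6-triisopropylphenyl)-1,1′-binaphthyl-2,2′-diyl hydrogen phosphate] (5 mol %), 4 Å MS, toluene, −30 °C; aqueous work-up
Reagents that add atoms: none
Why: Chiral phosphoric acid-catalysed asymmetric allylboration: the (R)-acid holds boronate and aldehyde in a chair transition state so that allyl adds to the Re face, which by analogy with aryl and alkenyl aldehydes sets the first stereocentre (C8 of the target) as R (to be confirmed by Mosher ester analysis), while the enoate and its E alkene are untouched.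

Step 2
Reactants: 3 ethyl (2E,4R)-4-hydroxy-3-methylhepta-2,6-dienoate
Product: 4 ethyl (2E,4R)-4-[(tert-butyldimethylsilyl)oxy]-3-methylhepta-2,6-dienoate
Conditions: TBSCl, imidazole, DMF, rt
Reagents that add atoms: tert-butyldimethylsilyl chloride, CC(C)(C)[Si](C)(C)Cl
Why: Imidazole-promoted silylation of the secondary allylic alcohol gives a TBS ether that survives base, hydride, AlMe3 and mild acid until the last step.

Step 3
Reactants: 4 ethyl (2E,4R)-4-[(tert-butyldimethylsilyl)oxy]-3-methylhepta-2,6-dienoate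
Product: 5 ethyl (2E,4R)-4-[(tert-butyldimethylsilyl)oxy]-3,7-dimethylocta-2,6-dienoate
Conditions: second-generation Grubbs catalyst RuCl2(=CHPh)(PCy3)(H2IMes) (5 mol %), 2-methyl-2-butene/CH2Cl2, 40 °C (sealed)
Reagents that add atoms: 2-methyl-2-butene, CC=C(C)C
Why: Olefin cross-metathesis: only the monosubstituted alkene enters the catalytic cycle, excess 2-methyl-2-butene caps it as the prenyl alkene with loss of propene, and the electron-poor trisubstituted enoate is inert.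

Step 4
Reactants: 5 ethyl (2E,4R)-4-[(tert-butyldimethylsilyl)oxy]-3,7-dimethylocta-2,6-dienoate
Product: 6 (2E,4R)-4-[(tert-butyldimethylsilyl)oxy]-3,7-dimethylocta-2,6-dienoic acid
Conditions: LiOH·H2O, THF/MeOH/H2O, rt to 40 °C; then aq. HCl to pH 3–4 at 0 °C
Reagents that add atoms: lithium hydroxide, [Li+].[OH-]
Why: Saponification of the ethyl ester; the E enoate cannot lactonise and the TBS ether is stable to LiOH and to brief mild acidification.

Step 5
Reactants: 6 (2E,4R)-4-[(tert-butyldimethylsilyl)oxy]-3,7-dimethylocta-2,6-dienoic acid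
Product: 8 ethyl (4E,6R)-6-[(tert-butyldimethylsilyl)oxy]-5,9-dimethyl-3-oxodeca-4,8-dienoate, via acyl imidazolide 7 (not isolated)
Conditions: CDI, THF, rt; then Mg(O2CCH2CO2Et)2, rt to 45 °C; aq. HCl (0.5 M) work-up
Reagents that add atoms: magnesium bis(monoethyl malonate), CCOC(=O)CC(=O)[O-].CCOC(=O)CC(=O)[O-].[Mg+2]; for intermediate 7 only: 1,1′-carbonyldiimidazole, O=C(n1ccnc1)n1ccnc1
Why: Masamune–Brooks chain extension: the acyl imidazolide C-acylates the magnesium malonate half-ester and the adduct loses CO2, giving the β-keto ester under near-neutral conditions that do not disturb the silyloxy stereocentre.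

Step 6
Reactants: 8 ethyl (4E,6R)-6-[(tert-butyldimethylsilyl)oxy]-5,9-dimethyl-3-oxodeca-4,8-dienoate
Product: 9 ethyl (3S,4E,6R)-6-[(tert-butyldimethylsilyl)oxy]-3-hydroxy-5,9-dimethyldeca-4,8-dienoate
Conditions: ketoreductase (Prelog-selective, NADPH-dependent, picked from a commercial screening panel), NADP+ (0.5 mol %), iPrOH (20% v/v), DMSO (5% v/v), KH2PO4/K2HPO4 buffer (0.1 M, pH 7.0), MgSO4 (2 mM), 30 °C
Reagents that add atoms: none
Why: Enzymatic ketone reduction by a ketoreductase: β-keto esters are privileged substrates, the enzyme passes the NADPH hydride to the Re face of the C3 ketone to give the 3S alcohol (C5 of the target) under catalyst control, isopropanol recycles the cofactor, and alkenes and esters are not touched.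

Step 7
Reactants: 9 ethyl (3S,4E,6R)-6-[(tert-butyldimethylsilyl)oxy]-3-hydroxy-5,9-dimethyldeca-4,8-dienoate
Product: 10 ethyl (3S,4E,6R)-6-[(tert-butyldimethylsilyl)oxy]-5,9-dimethyl-3-[(triethylsilyl)oxy]deca-4,8-dienoate
Conditions: TESCl, imidazole, CH2Cl2, 0 °C
Reagents that add atoms: chlorotriethylsilane, CC[Si](Cl)(CC)CC
Why: Silylation; the TES ether survives the next four steps yet can later be removed in the presence of the secondary TBS ether.

Step 8
Reactants: 10 ethyl (3S,4E,6R)-6-[(tert-butyldimethylsilyl)oxy]-5,9-dimethyl-3-[(triethylsilyl)oxy]deca-4,8-dienoate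
Product: 11 (3S,4E,6R)-6-[(tert-butyldimethylsilyl)oxy]-5,9-dimethyl-3-[(triethylsilyl)oxy]deca-4,8-dienal
Conditions: iBu2AlH (1.1 equiv), CH2Cl2, −78 °C; MeOH, then aq. KNaC4H4O6
Reagents that add atoms: none
Why: Partial ester reduction: at −78 °C the aluminium hemiacetal, stabilised by the β-silyloxy oxygen, does not collapse until work-up, so the aldehyde is released without over-reduction.

Step 9
Reactants: 11 (3S,4E,6R)-6-[(tert-butyldimethylsilyl)oxy]-5,9-dimethyl-3-[(triethylsilyl)oxy]deca-4,8-dienal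
Product: 12 (4S,5E,7R)-7-[(tert-butyldimethylsilyl)oxy]-6,10-dimethyl-4-[(triethylsilyl)oxy]undeca-5,9-dien-1-yne
Conditions: dimethyl (1-diazo-2-oxopropyl)phosphonate, K2CO3, MeOH, 0 °C to rt
Reagents that add atoms: dimethyl (1-diazo-2-oxopropyl)phosphonate (Ohira–Bestmann reagent), COP(=O)(OC)C(=[N+]=[N-])C(C)=O
Why: Ohira–Bestmann (Seyferth–Gilbert) homologation: the diazomethylphosphonate anion formed in situ adds to the aldehyde, and loss of phosphate and N2 with a 1,2-hydride shift gives the terminal alkyne under conditions mild enough for the β-silyloxy aldehyde.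

Step 10
Reactants: 12 (4S,5E,7R)-7-[(tert-butyldimethylsilyl)oxy]-6,10-dimethyl-4-[(triethylsilyl)oxy]undeca-5,9-dien-1-yne
Product: 15 (2E,5S,6E,8R)-8-[(tert-butyldimethylsilyl)oxy]-3,7,11-trimethyl-5-[(triethylsilyl)oxy]dodeca-2,6,10-trien-1-ol, via alkenyldimethylalane 13 (not isolated), via lithium alkenylalanate 14 (not isolated)
Conditions: AlMe3 (3 equiv), Cp2ZrCl2 (25 mol %), CH2Cl2, 0 °C to rt; evaporate; n-BuLi, THF/hexane, −78 °C; (CH2O)n, −78 °C to rt; aq. KNaC4H4O6
Reagents that add atoms: trimethylaluminium, C[Al](C)C; formaldehyde (from paraformaldehyde), C=O; for intermediate 14 only: n-butyllithium, [Li]CCCC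
Why: Negishi zirconium-catalysed carboalumination: syn addition of CH3–Al across the terminal alkyne puts the methyl on the internal carbon, and the derived alanate attacks formaldehyde with retention, so the C2=C3 alkene is formed as the E isomer.

Step 11
Reactants: 15 (2E,5S,6E,8R)-8-[(tert-butyldimethylsilyl)oxy]-3,7,11-trimethyl-5-[(triethylsilyl)oxy]dodeca-2,6,10-trien-1-ol; 16 7-hydroxy-2H-chromen-2-one (umbelliferone)
Product: 17 7-{[(2E,5S,6E,8R)-8-[(tert-butyldimethylsilyl)oxy]-3,7,11-trimethyl-5-[(triethylsilyl)oxy]dodeca-2,6,10-trien-1-yl]oxy}-2H-chromen-2-one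
Conditions: PPh3, DIAD, THF, 0 °C to rt
Reagents that add atoms: none
Why: Mitsunobu etherification: the acidic phenol (pKa about 8) displaces the activated primary allylic oxygen by SN2 at C1 without touching the silyl ethers or the alkene geometry.

Step 12
Reactants: 17 7-{[(2E,5S,6E,8R)-8-[(tert-butyldimethylsilyl)oxy]-3,7,11-trimethyl-5-[(triethylsilyl)oxy]dodeca-2,6,10-trien-1-yl]oxy}-2H-chromen-2-one
Product: 18 7-{[(2E,5S,6E,8R)-8-[(tert-butyldimethylsilyl)oxy]-5-hydroxy-3,7,11-trimethyldodeca-2,6,10-trien-1-yl]oxy}-2H-chromen-2-one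
Conditions: PPTS (0.2 equiv), MeOH/CH2Cl2 (1:1), 0 °C to rt
Reagents that add atoms: none
Why: Acid-catalysed methanolysis (selective desilylation) removes the triethylsilyl ether far faster than the secondary TBS ether, so only the C5 hydroxyl is freed.

Step 13
Reactants: 18 7-{[(2E,5S,6E,8R)-8-[(tert-butyldimethylsilyl)oxy]-5-hydroxy-3,7,11-trimethyldodeca-2,6,10-trien-1-yl]oxy}-2H-chromen-2-one
Product: 19 (2E,5S,6E,8R)-8-[(tert-butyldimethylsilyl)oxy]-3,7,11-trimethyl-1-[(2-oxo-2H-chromen-7-yl)oxy]dodeca-2,6,10-trien-5-yl acetate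
Conditions: Ac2O, pyridine, DMAP (cat.), CH2Cl2, 0 °C to rt
Reagents that add atoms: acetic anhydride, CC(=O)OC(C)=O
Why: DMAP-catalysed acetylation of the secondary allylic alcohol with retention at C5, since the C–O bond is not broken.

Step 14
Reactants: 19 (2E,5S,6E,8R)-8-[(tert-butyldimethylsilyl)oxy]-3,7,11-trimethyl-1-[(2-oxo-2H-chromen-7-yl)oxy]dodeca-2,6,10-trien-5-yl acetate
Product: 20 (2E,5S,6E,8R)-8-hydroxy-3,7,11-trimethyl-1-[(2-oxo-2H-chromen-7-yl)oxy]dodeca-2,6,10-trien-5-yl acetate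
Conditions: HF·pyridine, pyridine, THF, 0 °C to rt
Reagents that add atoms: none
Why: Fluoride-driven desilylation under buffered conditions leaves the allylic acetate, the aryl allyl ether and the coumarin lactone intact, and acetate migration across the E alkene is geometrically impossible.

**Compound list**

1 | ethyl (2E)-3-methyl-4-oxobut-2-enoate | CCOC(=O)/C=C(\C)C=O | starting material
2 | 2-allyl-4,4,5,5-tetramethyl-1,3,2-dioxaborolane | C=CCB1OC(C)(C)C(C)(C)O1 | starting material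
3 | ethyl (2E,4R)-4-hydroxy-3-methylhepta-2,6-dienoate | CCOC(=O)/C=C(\C)[C@H](O)CC=C | intermediate
4 | ethyl (2E,4R)-4-[(tert-butyldimethylsilyl)oxy]-3-methylhepta-2,6-dienoate | CCOC(=O)/C=C(\C)[C@H](O[Si](C)(C)C(C)(C)C)CC=C | intermediate
5 | ethyl (2E,4R)-4-[(tert-butyldimethylsilyl)oxy]-3,7-dimethylocta-2,6-dienoate | CCOC(=O)/C=C(\C)[C@H](O[Si](C)(C)C(C)(C)C)CC=C(C)C | intermediate
6 | (2E,4R)-4-[(tert-butyldimethylsilyl)oxy]-3,7-dimethylocta-2,6-dienoic acid | OC(=O)/C=C(\C)[C@H](O[Si](C)(C)C(C)(C)C)CC=C(C)C | intermediate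
7 | acyl imidazolide: (2E,4R)-4-[(tert-butyldimethylsilyl)oxy]-1-(1H-imidazol-1-yl)-3,7-dimethylocta-2,6-dien-1-one | O=C(/C=C(\C)[C@H](O[Si](C)(C)C(C)(C)C)CC=C(C)C)n1ccnc1 | intermediate
8 | ethyl (4E,6R)-6-[(tert-butyldimethylsilyl)oxy]-5,9-dimethyl-3-oxodeca-4,8-dienoate | CCOC(=O)CC(=O)/C=C(\C)[C@H](O[Si](C)(C)C(C)(C)C)CC=C(C)C | intermediate
9 | ethyl (3S,4E,6R)-6-[(tert-butyldimethylsilyl)oxy]-3-hydroxy-5,9-dimethyldeca-4,8-dienoate | CCOC(=O)C[C@H](O)/C=C(\C)[C@H](O[Si](C)(C)C(C)(C)C)CC=C(C)C | intermediate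
10 | ethyl (3S,4E,6R)-6-[(tert-butyldimethylsilyl)oxy]-5,9-dimethyl-3-[(triethylsilyl)oxy]deca-4,8-dienoate | CCOC(=O)C[C@H](O[Si](CC)(CC)CC)/C=C(\C)[C@H](O[Si](C)(C)C(C)(C)C)CC=C(C)C | intermediate
11 | (3S,4E,6R)-6-[(tert-butyldimethylsilyl)oxy]-5,9-dimethyl-3-[(triethylsilyl)oxy]deca-4,8-dienal | O=CC[C@H](O[Si](CC)(CC)CC)/C=C(\C)[C@H](O[Si](C)(C)C(C)(C)C)CC=C(C)C | intermediate
12 | (4S,5E,7R)-7-[(tert-butyldimethylsilyl)oxy]-6,10-dimethyl-4-[(triethylsilyl)oxy]undeca-5,9-dien-1-yne | C#CC[C@H](O[Si](CC)(CC)CC)/C=C(\C)[C@H](O[Si](C)(C)C(C)(C)C)CC=C(C)C | intermediate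
13 | alkenyldimethylalane: [(1E,4S,5E,7R)-7-[(tert-butyldimethylsilyl)oxy]-2,6,10-trimethyl-4-[(triethylsilyl)oxy]undeca-1,5,9-trien-1-yl]dimethylalane | C[Al](C)/C=C(\C)C[C@H](O[Si](CC)(CC)CC)/C=C(\C)[C@H](O[Si](C)(C)C(C)(C)C)CC=C(C)C | intermediate
14 | lithium alkenylalanate: lithium butyl[(1E,4S,5E,7R)-7-[(tert-butyldimethylsilyl)oxy]-2,6,10-trimethyl-4-[(triethylsilyl)oxy]undeca-1,5,9-trien-1-yl]dimethylalanate | [Li+].CCCC[Al-](C)(C)/C=C(\C)C[C@H](O[Si](CC)(CC)CC)/C=C(\C)[C@H](O[Si](C)(C)C(C)(C)C)CC=C(C)C | intermediate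
15 | (2E,5S,6E,8R)-8-[(tert-butyldimethylsilyl)oxy]-3,7,11-trimethyl-5-[(triethylsilyl)oxy]dodeca-2,6,10-trien-1-ol | OC/C=C(\C)C[C@H](O[Si](CC)(CC)CC)/C=C(\C)[C@H](O[Si](C)(C)C(C)(C)C)CC=C(C)C | intermediate
16 | 7-hydroxy-2H-chromen-2-one (umbelliferone) | Oc1ccc2ccc(=O)oc2c1 | starting material
17 | 7-{[(2E,5S,6E,8R)-8-[(tert-butyldimethylsilyl)oxy]-3,7,11-trimethyl-5-[(triethylsilyl)oxy]dodeca-2,6,10-trien-1-yl]oxy}-2H-chromen-2-one | CC[Si](CC)(CC)O[C@H](/C=C(\C)[C@H](O[Si](C)(C)C(C)(C)C)CC=C(C)C)C/C(C)=C/COc1ccc2ccc(=O)oc2c1 | intermediate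
18 | 7-{[(2E,5S,6E,8R)-8-[(tert-butyldimethylsilyl)oxy]-5-hydroxy-3,7,11-trimethyldodeca-2,6,10-trien-1-yl]oxy}-2H-chromen-2-one | O[C@H](/C=C(\C)[C@H](O[Si](C)(C)C(C)(C)C)CC=C(C)C)C/C(C)=C/COc1ccc2ccc(=O)oc2c1 | intermediate
19 | (2E,5S,6E,8R)-8-[(tert-butyldimethylsilyl)oxy]-3,7,11-trimethyl-1-[(2-oxo-2H-chromen-7-yl)oxy]dodeca-2,6,10-trien-5-yl acetate | CC(=O)O[C@H](/C=C(\C)[C@H](O[Si](C)(C)C(C)(C)C)CC=C(C)C)C/C(C)=C/COc1ccc2ccc(=O)oc2c1 | intermediate
20 | (2E,5S,6E,8R)-8-hydroxy-3,7,11-trimethyl-1-[(2-oxo-2H-chromen-7-yl)oxy]dodeca-2,6,10-trien-5-yl acetate | CC(=O)O[C@H](/C=C(\C)[C@H](O)CC=C(C)C)C/C(C)=C/COc1ccc2ccc(=O)oc2c1 | target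

**Step count and risks**

Total step count: 14. Longest linear sequence: 14 steps (1 to 20); umbelliferone 16 enters at step 11.

The three steps most likely to fail:

Step 6. The ketoreductase may not accept the bulky, lipophilic keto ester, or the panel may only offer the wrong facial preference. The fallback sets out from 8: NaBH4 with CeCl3·7H2O in MeOH at −40 °C reduces the ketone without selectivity to the C3-epimeric alcohol mixture ethyl (3RS,4E,6R)-6-[(tert-butyldimethylsilyl)oxy]-3-hydroxy-5,9-dimethyldeca-4,8-dienoate F1. A lipase (Burkholderia cepacia lipase, vinyl acetate, MTBE, 30 °C) then acetylates only the 3R epimer, as expected from the Kazlauskas rule, to the acetate ethyl (3R,4E,6R)-3-(acetyloxy)-6-[(tert-butyldimethylsilyl)oxy]-5,9-dimethyldeca-4,8-dienoate F2. The untouched 3S alcohol is separated by chromatography, and this is where the route comes back at 9.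

Step 9. The β-silyloxy aldehyde can lose silanol to a conjugated dienal, or the TES ether can be cleaved, under K2CO3/MeOH. The fallback sets out from 11 and avoids the basic methanol: Corey–Fuchs olefination (CBr4, PPh3, Et3N, CH2Cl2, 0 °C) gives the dibromoalkene (4S,5E,7R)-1,1-dibromo-7-[(tert-butyldimethylsilyl)oxy]-6,10-dimethyl-4-[(triethylsilyl)oxy]undeca-1,5,9-triene F3. Treatment with n-BuLi (2.2 equiv, THF, −78 °C) and an aq. NH4Cl quench then gives the alkyne, coming back at 12.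

Step 10. AlMe3 may ionise the allylic silyl ethers, or the methylalumination may be sluggish or give the regioisomer. The fallback sets out from 12 and builds the same alkene by hydroxyl-directed chemistry: n-BuLi (THF, −78 °C) then (CH2O)n gives the propargylic alcohol (5S,6E,8R)-8-[(tert-butyldimethylsilyl)oxy]-7,11-dimethyl-5-[(triethylsilyl)oxy]dodeca-6,10-dien-2-yn-1-ol F4. Trans-hydroalumination with NaAlH2(OCH2CH2OMe)2 (THF, 0 °C) and iodination (I2, −78 °C) gives the vinyl iodide (2Z,5S,6E,8R)-8-[(tert-butyldimethylsilyl)oxy]-3-iodo-7,11-dimethyl-5-[(triethylsilyl)oxy]dodeca-2,6,10-trien-1-ol F5. Me2CuLi (excess, Et2O, 0 °C) replaces iodine by methyl with retention of geometry and comes back at 15.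

**Further compounds**

F1 | step 6 | ethyl (3RS,4E,6R)-6-[(tert-butyldimethylsilyl)oxy]-3-hydroxy-5,9-dimethyldeca-4,8-dienoate | CCOC(=O)CC(O)/C=C(\C)[C@H](O[Si](C)(C)C(C)(C)C)CC=C(C)C
F2 | step 6 | ethyl (3R,4E,6R)-3-(acetyloxy)-6-[(tert-butyldimethylsilyl)oxy]-5,9-dimethyldeca-4,8-dienoate | CCOC(=O)C[C@@H](OC(C)=O)/C=C(\C)[C@H](O[Si](C)(C)C(C)(C)C)CC=C(C)C
F3 | step 9 | (4S,5E,7R)-1,1-dibromo-7-[(tert-butyldimethylsilyl)oxy]-6,10-dimethyl-4-[(triethylsilyl)oxy]undeca-1,5,9-triene | BrC(Br)=CC[C@H](O[Si](CC)(CC)CC)/C=C(\C)[C@H](O[Si](C)(C)C(C)(C)C)CC=C(C)C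
F4 | step 10 | (5S,6E,8R)-8-[(tert-butyldimethylsilyl)oxy]-7,11-dimethyl-5-[(triethylsilyl)oxy]dodeca-6,10-dien-2-yn-1-ol | OCC#CC[C@H](O[Si](CC)(CC)CC)/C=C(\C)[C@H](O[Si](C)(C)C(C)(C)C)CC=C(C)C
F5 | step 10 | (2Z,5S,6E,8R)-8-[(tert-butyldimethylsilyl)oxy]-3-iodo-7,11-dimethyl-5-[(triethylsilyl)oxy]dodeca-2,6,10-trien-1-ol | OC/C=C(\I)C[C@H](O[Si](CC)(CC)CC)/C=C(\C)[C@H](O[Si](C)(C)C(C)(C)C)CC=C(C)C
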